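Everything rests on reading the C3(=CH)–C4(O) edge of the butanolide ring (O1, C2, C3, C4, C5) as a Morita–Baylis–Hillman retron. C3 is the α-carbon of an enoate whose ester oxygen O1 sits on C5, next to carbinol carbon C4. Opening C3–C4 gives an acyclic (E)-enoate ester of (R)-2-hydroxy-4-methylpent-3-enal. A phosphine-catalysed isomerisation of this aldehyde closes the lactone, sets C4 trans to the C5 isobutenyl group and rewrites the enoate alkene as the exocyclic E-alkylidene in one atom-economical operation. The precursor comes from a nerol-derived C14 acid and a glyceraldehyde-derived C6 alcohol.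

Key step: step 11

Remark: (S)-glyceraldehyde acetonide and the pentane solution of (+)-Ipc2B(allyl) are taken as purchasable. O1–C5 denote the lactone ring (C2 carbonyl, C3 alkylidene carbon, C4 acetoxy carbon, C5 isobutenyl carbon), and C8 denotes the side-chain carbinol.

Step 1
Reactants: 1 nerol
Product: 2 neryl benzoate
Conditions: BzCl, Et3N, DMAP (cat.), CH2Cl2, 0 °C to rt
Reagents that add atoms: benzoyl chloride, O=C(Cl)c1ccccc1
Why: DMAP-catalysed O-acylation of the primary allylic alcohol, which leaves the Z-alkene untouched and makes the C2=C3 alkene electron-poorer than the distal one for step 2.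

Step 2
Reactants: 2 neryl benzoate
Product: 4 (2Z,6E)-3,7-dimethyl-8-oxoocta-2,6-dien-1-yl benzoate, via allylic alcohol 3 (not isolated)
Conditions: SeO2 (1.2 equiv), 1,4-dioxane, 80 °C
Reagents that add atoms: selenium dioxide, O=[Se]=O
Why: Riley allylic oxidation (ene reaction followed by [2,3]-sigmatropic shift) should pick the electron-richer distal alkene and its E-methyl group, and the excess oxidant carries alcohol 3 on to the E-enal.

Step 3
Reactants: 4 (2Z,6E)-3,7-dimethyl-8-oxoocta-2,6-dien-1-yl benzoate
Product: 6 (2Z,6E,8R)-8-hydroxy-3,7-dimethylundeca-2,6,10-trien-1-yl benzoate, via borinate ester 5 (not isolated)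
Conditions: (+)-Ipc2B(allyl), Et2O, −78 °C; then NaBO3·4H2O, THF–H2O, rt
Reagents that add atoms: (+)-B-allyldiisopinocampheylborane of the (−)-α-pinene series, C=CCB([C@H]1C[C@H]2C[C@@H]([C@@H]1C)C2(C)C)[C@H]1C[C@H]2C[C@@H]([C@@H]1C)C2(C)C
Why: Brown allylboration through a chair-like Zimmerman–Traxler transition state, in which the isopinocampheyl groups of the (−)-α-pinene series steer the allyl group to the Re face of the formyl carbon and so set 8R, while the mild perborate work-up of borinate 5 spares the benzoate.

Step 4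
Reactants: 6 (2Z,6E,8R)-8-hydroxy-3,7-dimethylundeca-2,6,10-trien-1-yl benzoate
Product: 7 (2Z,6E,8R)-8-acetoxy-3,7-dimethylundeca-2,6,10-trien-1-yl benzoate
Conditions: Ac2O, pyridine, DMAP (cat.), 0 °C to rt
Reagents that add atoms: acetic anhydride, CC(=O)OC(C)=O
Why: DMAP-catalysed acetylation at oxygen, so the C8–O bond and its R configuration are not touched.

Step 5
Reactants: 7 (2Z,6E,8R)-8-acetoxy-3,7-dimethylundeca-2,6,10-trien-1-yl benzoate; 8 acrylic acid
Product: 9 (2E,5R,6E,10Z)-5-acetoxy-12-(benzoyloxy)-6,10-dimethyldodeca-2,6,10-trienoic acid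
Conditions: second-generation Hoveyda–Grubbs catalyst (5 mol %), 1,4-benzoquinone (10 mol %), CH2Cl2, 40 °C
Reagents that add atoms: none
Why: Olefin cross-metathesis of an unhindered terminal alkene with the electron-poor acrylic partner should give the E-enoic acid under thermodynamic control, while both trisubstituted alkenes are too hindered to enter the cycle.

Step 6
Reactants: 10 (S)-2,2-dimethyl-1,3-dioxolane-4-carbaldehyde
Product: 11 (R)-2,2-dimethyl-4-(2-methylprop-1-enyl)-1,3-dioxolane
Conditions: i-PrPPh3I, n-BuLi, THF, 0 °C; then 10, −78 °C to rt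
Reagents that add atoms: isopropyltriphenylphosphonium iodide, CC(C)[P+](c1ccccc1)(c1ccccc1)c1ccccc1.[I-]
Why: Wittig olefination with a non-stabilised ylide at low temperature, fast enough to leave the α-alkoxy stereocentre unepimerised (the descriptor changes from S to R only because the ranking of the substituents changes).

Step 7
Reactants: 11 (R)-2,2-dimethyl-4-(2-methylprop-1-enyl)-1,3-dioxolane
Product: 12 (R)-4-methylpent-3-ene-1,2-diol
Conditions: AcOH–H2O (4:1), rt
Reagents that add atoms: none
Why: Acid-catalysed acetal hydrolysis breaks only the bonds to the acetal carbon, so the allylic C–O bond and its configuration stay.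

Step 8
Reactants: 12 (R)-4-methylpent-3-ene-1,2-diol
Product: 13 (R)-4-methyl-1-(triethylsilyloxy)pent-3-en-2-ol
Conditions: Et3SiCl (1.05 equiv), imidazole, CH2Cl2, −40 °C
Reagents that add atoms: chlorotriethylsilane, CC[Si](Cl)(CC)CC
Why: Sterically controlled silylation, in which the primary hydroxyl reacts far faster than the flanked secondary allylic one at low temperature.

Step 9
Reactants: 9 (2E,5R,6E,10Z)-5-acetoxy-12-(benzoyloxy)-6,10-dimethyldodeca-2,6,10-trienoic acid; 13 (R)-4-methyl-1-(triethylsilyloxy)pent-3-en-2-ol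
Product: 14 (R)-4-methyl-1-(triethylsilyloxy)pent-3-en-2-yl (2E,5R,6E,10Z)-5-acetoxy-12-(benzoyloxy)-6,10-dimethyldodeca-2,6,10-trienoate
Conditions: dicyclohexylcarbodiimide, DMAP (10 mol %), CH2Cl2, 0 °C to rt
Reagents that add atoms: none
Why: Steglich esterification activates the acid and not the alcohol, so the C–O bond at the future C5 is kept with retention and the allylic system is not ionised.

Step 10
Reactants: 14 silyl ether ester
Product: 16 (R)-4-methyl-1-oxopent-3-en-2-yl (2E,5R,6E,10Z)-5-acetoxy-12-(benzoyloxy)-6,10-dimethyldodeca-2,6,10-trienoate, via primary alcohol 15 (not isolated)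
Conditions: IBX (3 equiv), DMSO, rt; rapid extractive work-up, used at once
Reagents that add atoms: none
Why: Oxidative desilylation: IBX in DMSO is known to cleave primary triethylsilyl ethers and to oxidise the freed alcohol 15 in the same flask, and its base-free medium should spare the epimerisable α-acyloxy-β,γ-unsaturated aldehyde.

Step 11
Reactants: 16 enoate aldehyde
Product: 19 (2Z,6E,8R,10E)-8-acetoxy-10-[(4S,5R)-4-hydroxy-5-(2-methylprop-1-enyl)-2-oxooxolan-3-ylidene]-3,7-dimethyldeca-2,6-dien-1-yl benzoate, via phosphonium enolate 17 (not isolated), via phosphonium aldolate 18 (not isolated)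
Conditions: PMe3 (0.3 equiv), PhOH (0.3 equiv), degassed THF, 0 °C to rt
Reagents that add atoms: trimethylphosphine, CP(C)C (bound in 17 and 18, expelled again on the way to 19)
Why: Intramolecular Morita–Baylis–Hillman reaction: PMe3 adds reversibly to the β-carbon of the enoate of 16, C3 of phosphonium enolate 17 attacks the formyl carbon C4 to give aldolate 18, and a phenol-relayed proton shift from C3 followed by E1cB loss of PMe3 restores the C3=CH bond. The closest known cases are the amine-catalysed closures of acrylate esters of α-hydroxy aldehydes to α-methylene-β-hydroxy-γ-lactones and the PMe3-catalysed carbocyclisations of β-alkyl enoates onto enolisable aldehydes. The lactone ring closes in the 5-(enolendo)-exo-trig mode, which is slow but proven in those ester-tethered cases. C4 is controlled by C5: in the envelope-shaped transition state the formyl oxygen turns away from the isobutenyl group, and because the aldol step is reversible the more stable 4,5-trans (4S,5R) lactone should be funnelled out. The enoate geometry is erased in 17 and rewritten in the elimination, where the side chain avoids the enolate oxygen on C2 and ends cis to C4, so E- or Z-enoate would converge on the E-alkylidene, which reversible phosphine addition to 19 should also favour. The step needs conjugate addition and aldol capture to outrun enolisation of the α-acyloxy aldehyde and vinylogous loss of the C8 acetate; the substrate secures this through the electron-poor alkoxy group that activates the enoate and through the formyl group held five atoms from C3, supported by the weakly basic phosphine and the phenol buffer.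

Step 12
Reactants: 19 hydroxy lactone
Product: 20 (2Z,6E,8R,10E)-8-acetoxy-10-[(4S,5R)-4-acetoxy-5-(2-methylprop-1-enyl)-2-oxooxolan-3-ylidene]-3,7-dimethyldeca-2,6-dien-1-yl benzoate (target)
Conditions: Ac2O, pyridine, CH2Cl2, 0 °C
Reagents that add atoms: acetic anhydride, CC(=O)OC(C)=O
Why: Acetylation of the secondary allylic alcohol at oxygen with retention at C4, run cold and without nucleophilic catalyst so that the newly formed allylic acetate is not displaced in the SN2′ sense.

Compound list
1 | nerol, (2Z)-3,7-dimethylocta-2,6-dien-1-ol | CC(C)=CCC/C(C)=C\CO | starting material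
2 | neryl benzoate | CC(C)=CCC/C(C)=C\COC(=O)c1ccccc1 | intermediate
3 | (2Z,6E)-8-hydroxy-3,7-dimethylocta-2,6-dien-1-yl benzoate | OC/C(C)=C/CC/C(C)=C\COC(=O)c1ccccc1 | intermediate
4 | (2Z,6E)-3,7-dimethyl-8-oxoocta-2,6-dien-1-yl benzoate | O=C/C(C)=C/CC/C(C)=C\COC(=O)c1ccccc1 | intermediate
5 | diisopinocampheylborinate ester of 6 | C=CC[C@@H](OB([C@H]1C[C@H]2C[C@@H]([C@@H]1C)C2(C)C)[C@H]1C[C@H]2C[C@@H]([C@@H]1C)C2(C)C)/C(C)=C/CC/C(C)=C\COC(=O)c1ccccc1 | intermediate
6 | (2Z,6E,8R)-8-hydroxy-3,7-dimethylundeca-2,6,10-trien-1-yl benzoate | O[C@H](CC=C)/C(C)=C/CC/C(C)=C\COC(=O)c1ccccc1 | intermediate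
7 | (2Z,6E,8R)-8-acetoxy-3,7-dimethylundeca-2,6,10-trien-1-yl benzoate | CC(=O)O[C@H](CC=C)/C(C)=C/CC/C(C)=C\COC(=O)c1ccccc1 | intermediate
8 | acrylic acid | C=CC(=O)O | starting material
9 | (2E,5R,6E,10Z)-5-acetoxy-12-(benzoyloxy)-6,10-dimethyldodeca-2,6,10-trienoic acid | CC(=O)O[C@H](C/C=C/C(=O)O)/C(C)=C/CC/C(C)=C\COC(=O)c1ccccc1 | intermediate
10 | (S)-2,2-dimethyl-1,3-dioxolane-4-carbaldehyde | O=C[C@@H]1COC(C)(C)O1 | starting material
11 | (R)-2,2-dimethyl-4-(2-methylprop-1-enyl)-1,3-dioxolane | CC(C)=C[C@@H]1COC(C)(C)O1 | intermediate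
12 | (R)-4-methylpent-3-ene-1,2-diol | CC(C)=C[C@@H](O)CO | intermediate
13 | (R)-4-methyl-1-(triethylsilyloxy)pent-3-en-2-ol | CC(C)=C[C@@H](O)CO[Si](CC)(CC)CC | intermediate
14 | (R)-4-methyl-1-(triethylsilyloxy)pent-3-en-2-yl ester of acid 9 | CC(=O)O[C@H](C/C=C/C(=O)O[C@H](C=C(C)C)CO[Si](CC)(CC)CC)/C(C)=C/CC/C(C)=C\COC(=O)c1ccccc1 | intermediate
15 | (R)-1-hydroxy-4-methylpent-3-en-2-yl ester of acid 9 | CC(=O)O[C@H](C/C=C/C(=O)O[C@H](C=C(C)C)CO)/C(C)=C/CC/C(C)=C\COC(=O)c1ccccc1 | intermediate
16 | (R)-4-methyl-1-oxopent-3-en-2-yl ester of acid 9 | CC(=O)O[C@H](C/C=C/C(=O)O[C@H](C=C(C)C)C=O)/C(C)=C/CC/C(C)=C\COC(=O)c1ccccc1 | intermediate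
17 | β-(trimethylphosphonio) ester enolate from 16 (zwitterion, new centre undefined) | CC(=O)O[C@H](CC([P+](C)(C)C)C=C([O-])O[C@H](C=C(C)C)C=O)/C(C)=C/CC/C(C)=C\COC(=O)c1ccccc1 | intermediate
18 | ring-closed phosphonium aldolate (zwitterion, C3 and the phosphonium carbon undefined) | CC(=O)O[C@H](CC([P+](C)(C)C)C1C(=O)O[C@H](C=C(C)C)[C@H]1[O-])/C(C)=C/CC/C(C)=C\COC(=O)c1ccccc1 | intermediate
19 | (4S,5R)-4-hydroxy-3-(E)-alkylidene lactone | CC(=O)O[C@H](C/C=C1/C(=O)O[C@H](C=C(C)C)[C@H]1O)/C(C)=C/CC/C(C)=C\COC(=O)c1ccccc1 | intermediate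
20 | CNP0262857.1 | CC(=O)O[C@H](C/C=C1/C(=O)O[C@H](C=C(C)C)[C@H]1OC(C)=O)/C(C)=C/CC/C(C)=C\COC(=O)c1ccccc1 | target

Total steps: 12. Longest linear sequence: 9 steps (steps 1–5 and 9–12, from nerol).

Steps most likely to fail

**Step 11.**
- Phosphine addition to the β-alkyl enoate may be too slow, so that proton-transfer processes take over. These are enolisation of the α-acyloxy aldehyde (epimerisation at C5 or drift of the isobutenyl double bond into conjugation), vinylogous elimination of acetic acid at C8, and incomplete control of alkene geometry or of the 4,5-relationship.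
- The fallback sets out from 13 and 8 and comes back to the route at 20.
- Silyl ether 13 is esterified with acrylic acid 8 (dicyclohexylcarbodiimide, DMAP) to (R)-4-methyl-1-(triethylsilyloxy)pent-3-en-2-yl acrylate F1.
- IBX in DMSO takes F1 through (R)-1-hydroxy-4-methylpent-3-en-2-yl acrylate F2 to (R)-4-methyl-1-oxopent-3-en-2-yl acrylate F3.
- This unsubstituted acrylate belongs to the substrate class for which the amine-catalysed closure is established. It is cyclised with DABCO in CH2Cl2, again by forming C3–C4, to (4S,5R)-4-hydroxy-3-methylidene-5-(2-methylprop-1-enyl)oxolan-2-one F4.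
- Ac2O and pyridine give (4S,5R)-4-acetoxy-3-methylidene-5-(2-methylprop-1-enyl)oxolan-2-one F5.
- Cross-metathesis of F5 with 7 (second-generation Hoveyda–Grubbs catalyst, 2,6-dichloro-1,4-benzoquinone, CH2Cl2, 40 °C) attaches the chain as the E-alkylidene and gives 20.

**Step 10.**
- The one-pot process may stall at the alcohol stage. That would allow the acyl group to shift from the secondary to the primary oxygen, or the aldehyde may degrade on long contact with the oxidant.
- The fallback unveils the formyl group by C–C cleavage instead of alcohol oxidation. It sets out from 10 and 9 and comes back at 16.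
- 2-Methylprop-1-enylmagnesium bromide adds to 10 in THF at −78 °C under Felkin–Anh control. After chromatographic removal of the epimer this gives (1R)-1-[(4S)-2,2-dimethyl-1,3-dioxolan-4-yl]-3-methylbut-2-en-1-ol F6.
- Steglich esterification with 9 gives the acetonide ester F7.
- Aqueous acetic acid frees the glycol ester F8.
- NaIO4 in THF–pH 7 buffer cleaves the glycol within minutes under neutral conditions to give 16.

**Step 2.**
- The oxidation may stop unevenly between alcohol and aldehyde, run on to over-oxidation, erode the Z-alkene on heating or leave selenium residues that poison later catalysts.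
- The fallback rebuilds the enal by chain shortening and olefination. It sets out from 2 and comes back at 4.
- mCPBA (1 equiv, CH2Cl2, 0 °C) epoxidises the electron-richer distal alkene to (2Z)-5-(3,3-dimethyloxiran-2-yl)-3-methylpent-2-en-1-yl benzoate F9.
- H5IO6 in THF–H2O cleaves F9 to (2Z)-3-methyl-6-oxohex-2-en-1-yl benzoate F10.
- The stabilised ylide 2-(triphenylphosphoranylidene)propanal in warm toluene converts F10 E-selectively into 4.

Further compounds
F1 | step 11 | (R)-4-methyl-1-(triethylsilyloxy)pent-3-en-2-yl acrylate | C=CC(=O)O[C@H](C=C(C)C)CO[Si](CC)(CC)CC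
F2 | step 11 | (R)-1-hydroxy-4-methylpent-3-en-2-yl acrylate | C=CC(=O)O[C@H](C=C(C)C)CO
F3 | step 11 | (R)-4-methyl-1-oxopent-3-en-2-yl acrylate | C=CC(=O)O[C@H](C=C(C)C)C=O
F4 | step 11 | (4S,5R)-4-hydroxy-3-methylidene-5-(2-methylprop-1-enyl)oxolan-2-one | C=C1C(=O)O[C@H](C=C(C)C)[C@H]1O
F5 | step 11 | (4S,5R)-4-acetoxy-3-methylidene-5-(2-methylprop-1-enyl)oxolan-2-one | C=C1C(=O)O[C@H](C=C(C)C)[C@H]1OC(C)=O
F6 | step 10 | (1R)-1-[(4S)-2,2-dimethyl-1,3-dioxolan-4-yl]-3-methylbut-2-en-1-ol | CC(C)=C[C@@H](O)[C@@H]1COC(C)(C)O1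
F7 | step 10 | acetonide ester of acid 9 with F6 | CC(=O)O[C@H](C/C=C/C(=O)O[C@H](C=C(C)C)[C@@H]1COC(C)(C)O1)/C(C)=C/CC/C(C)=C\COC(=O)c1ccccc1
F8 | step 10 | glycol ester from F7 | CC(=O)O[C@H](C/C=C/C(=O)O[C@H](C=C(C)C)[C@@H](O)CO)/C(C)=C/CC/C(C)=C\COC(=O)c1ccccc1
F9 | step 2 | (2Z)-5-(3,3-dimethyloxiran-2-yl)-3-methylpent-2-en-1-yl benzoate | CC1(C)OC1CC/C(C)=C\COC(=O)c1ccccc1
F10 | step 2 | (2Z)-3-methyl-6-oxohex-2-en-1-yl benzoate | O=CCC/C(C)=C\COC(=O)c1ccccc1
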